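Which flask ends with more bis adduct: south-west, charged heavily with starting material and stopped late, or south, charged lightly and stopped early?

| flask | starting material | coupling partner | temperature | remark | time |
|---|---|---|---|---|---|
| epsilon | 0.10 mM | 0.26 mM | −25 °C | run made earlier |  |
| gamma | 0.13 mM | 0.26 mM | −14 °C | run made earlier |  |
| south-west | 0.20 mM | 0.260 mM | −20 °C |  | 5.0 min |
| south | 0.12 mM | 0.260 mM | −20 °C |  | 1.2 min |

| run | time / min | bis adduct / % |
|---|---|---|
| epsilon | 0.250 | 6.2 |
| epsilon | 0.667 | 25.4 |
| epsilon | 1.50 | 51.2 |
| epsilon | 4.00 | 69.4 |
| gamma | 0.250 | 17.7 |
| gamma | 0.667 | 42.4 |
| gamma | 1.50 | 54.3 |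
| gamma | 4.00 | 59.5 |

(scatter of a reading: 0.5 percentage points)

- the winner by amount of bis adduct, in percent of the starting material charged; "neither" if no more than 2 percentage points parts them (south-west / south / neither)
- how much bis adduct is there at the end, in percent of the starting material charged: south-west
- how much bis adduct is there at the end, in percent of the starting material charged: south



Two chemists disagree. The first trusts the clock. The epsilon and gamma runs stood at 69.4% and 59.5% at 4.00 min. South-west runs at a temperature between theirs and for longer, 5.0 min, so she expects about 64.5%. South stops at 1.2 min, before the 1.50 min readings of 51.2% and 54.3%, so she expects south-west to win.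

The second counts coupling partner, since each bis adduct takes two. For south-west, charged [coupling partner] over twice the charged [starting material] gives 65.0%. This partner roof, the share of the starting material charged that the coupling partner can carry to bis adduct at two to each, stood at 130% in epsilon and 100% in gamma. It stands at 108% in south. The roof of south-west lies below the whole charge, so coupling partner is the limiting reagent of south-west. The clock's figure sits just under the roof of south-west, which she thinks too close: the slow start of the readings suggests a stage before bis adduct, and what stands at that stage has taken coupling partner without yet giving bis adduct.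

The roof gives her a bound, not a figure. Her figure is the forecast's, on the grounds “only 1.3 equivalents of partner, so partner runs out”: 42% for south-west (from 34% to 48%), 47% for south (from 43% to 51%), winner south.

South-west ends with 31.1% of bis adduct and south with 49.2%, so south wins as forecast, while the south-west figure stood 11 percentage points too high. At 5.00 min south-west also holds 17.9% as isomer of the product. Bis adduct, isomer and half of the 31.6% of single product sum to 64.8% against the roof of 65.0%, with 0.24% of the coupling partner left. The clock's view holds in south, whose roof clears the charge: there bis adduct stands at 55.4% at 12.0 min, more than at the asked time.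

    starting material + coupling partner → single product (k = 169 L mol⁻¹ s⁻¹, Ea = 37.0 kJ mol⁻¹)
    2 starting material → self-condensation product (k = 0.0961 L mol⁻¹ s⁻¹, Ea = 46.0 kJ mol⁻¹)
    bis adduct ⇌ isomer of the product (K = 0.805, k = 0.00321 s⁻¹, Ea = 64.0 kJ mol⁻¹, ΔH = −41.0 kJ mol⁻¹)
    coupling partner + single product → bis adduct (k = 170 L mol⁻¹ s⁻¹, Ea = 36.0 kJ mol⁻¹)
    (constants at −20 °C)

Take the neighbour of south charged with 0.65 mM of coupling partner. Its roof is 271%, far above the whole charge, so the reckoning sets no cap from coupling partner below the whole charge. At 1.20 min that flask holds 84.5% of bis adduct and 1.94% of single product.

(Readings and results are calculated from invented constants, and the scatter is random.)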